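**Retrosynthetic overview**
1. Target 20 ⇐ O8‑TES ether 19 ⇐ acetylation of the 3‑hydroxy‑decanolide 18.
2. 18 ⇐ 4→10 ring expansion: the C9–OH of 17 is inserted into the acyl–O bond of its own trans‑β‑lactone (C1–O9 made, C1–O3 broken).
3. 17 ⇐ Lindlar (4Z) ⇐ 16 ⇐ C9–C10 bond: α‑silyloxy aldehyde 11 + bis(4‑acetoxypentyl)zinc 15, made from (S)‑pent‑4‑en‑2‑ol 12.
4. 11 ⇐ trans‑β‑lactone 10 ⇐ C2–C3 and O3–C1 bonds: ynal 8 + propionyl bromide 9. 8 ⇐ (R)‑glycidol 1 + 1‑TMS‑propyne 3 + DMF.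
5. Ring order: the oxetan‑2‑one forms first (step 4). The ten‑membered lactone forms second (step 9) and grows out of the first ring.

Assumption: decanolide numbering is used throughout (C1 = lactone C=O, C9 = ring carbinol carbon, C13 = side‑chain carbinol carbon). The SMILES reads as (2R,3R,4Z,8S,9R,13S), that is 2,3‑anti and 8,9‑anti. Compounds 1, 3, 9 and 12 are taken as commercial.

**Step 1**
Reactants: 1 (R)‑glycidol
Product: 2 (S)‑triethyl(oxiran‑2‑ylmethoxy)silane
Conditions: TESCl, imidazole, CH2Cl2, 0 °C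
Reagents that add atoms: chlorotriethylsilane, CC[Si](Cl)(CC)CC
Why: Routine O‑silylation of the primary alcohol; the epoxide CH (future C8) is not touched, and its descriptor changes from R to S only through CIP priorities.

**Step 2**
Reactants: 2 (S)‑triethyl(oxiran‑2‑ylmethoxy)silane; 3 1‑(trimethylsilyl)propyne
Product: 6 (S)‑5,6‑bis(triethylsilyloxy)‑1‑(trimethylsilyl)hex‑1‑yne, via [3‑(trimethylsilyl)prop‑2‑yn‑1‑yl]lithium 4 (not isolated), via lithium (S)‑1‑(triethylsilyloxy)‑6‑(trimethylsilyl)hex‑5‑yn‑2‑olate 5 (not isolated)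
Conditions: 3, n‑BuLi, TMEDA, THF, −78 → 0 °C; 2, 0 °C → rt; then TESCl, 0 °C
Reagents that add atoms: chlorotriethylsilane, CC[Si](Cl)(CC)CC
Why: SN2 opening of the terminal epoxide at its CH2 by the propargylic lithium makes C6–C7 and leaves C8 untouched; the alkoxide is trapped in situ as a second TES ether, so any O→O silyl migration is degenerate.

**Step 3**
Reactants: 6 (S)‑5,6‑bis(triethylsilyloxy)‑1‑(trimethylsilyl)hex‑1‑yne
Product: 8 (S)‑6,7‑bis(triethylsilyloxy)hept‑2‑ynal, via [(S)‑5,6‑bis(triethylsilyloxy)hex‑1‑yn‑1‑yl]lithium 7 (not isolated)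
Conditions: MeLi·LiBr, THF, 0 °C → rt; DMF, −78 → 0 °C; inverse quench into 10 % aq KH2PO4/MTBE
Reagents that add atoms: N,N‑dimethylformamide, CN(C)C=O
Why: MeLi cleaves only the C(sp)–SiMe3 bond to give the lithium acetylide, which is formylated with DMF (acetylide formylation); the buffered inverse quench keeps the amine from adding to the ynal.

**Step 4**
Reactants: 8 (S)‑6,7‑bis(triethylsilyloxy)hept‑2‑ynal; 9 propionyl bromide
Product: 10 (3R,4S)‑4‑[(5S)‑5,6‑bis(triethylsilyloxy)hex‑1‑yn‑1‑yl]‑3‑methyloxetan‑2‑one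
Conditions: 9 (3 equiv), iPr2NEt, chiral Al(III)–salen catalyst with two pyridinium bromide side arms (10 mol %, the enantiomer that leaves the aldehyde Si face open), CH2Cl2, −70 °C
Reagents that add atoms: none
Why: Trans‑selective catalytic asymmetric acyl halide–aldehyde cyclocondensation (stepwise aldol–lactonisation); the ion‑paired acyl bromide enolate attacks the Al‑bound, non‑enolisable ynal through an open anti‑aldol transition state on the Si face, which sets C2 (R) and C3 under catalyst control and closes the trans‑lactone with retention.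

**Step 5**
Reactants: 10 (3R,4S)‑4‑[(5S)‑5,6‑bis(triethylsilyloxy)hex‑1‑yn‑1‑yl]‑3‑methyloxetan‑2‑one
Product: 11 (S)‑6‑[(2S,3R)‑3‑methyl‑4‑oxooxetan‑2‑yl]‑2‑(triethylsilyloxy)hex‑5‑ynal
Conditions: (COCl)2, DMSO, CH2Cl2, −78 → −40 °C; Et3N, −78 → −20 °C
Reagents that add atoms: none
Why: Swern oxidation run directly on the silyl ether; only the unhindered primary O–TES attacks the chlorosulfonium salt and is oxidised to the aldehyde, while the secondary TES ether and the β‑lactone survive and C8 is not epimerised at low temperature.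

**Step 6**
Reactants: 12 (S)‑pent‑4‑en‑2‑ol
Product: 13 (S)‑pent‑4‑en‑2‑yl acetate
Conditions: Ac2O, Et3N, DMAP (cat.), CH2Cl2, 0 °C → rt
Reagents that add atoms: acetic anhydride, CC(=O)OC(C)=O
Why: DMAP‑catalysed acetylation at oxygen; the C13 stereocentre comes from the starting alcohol and is retained.

**Step 7**
Reactants: 11 (S)‑6‑[(2S,3R)‑3‑methyl‑4‑oxooxetan‑2‑yl]‑2‑(triethylsilyloxy)hex‑5‑ynal; 13 (S)‑pent‑4‑en‑2‑yl acetate
Product: 16 (2S,6R,7S)‑6‑hydroxy‑11‑[(2S,3R)‑3‑methyl‑4‑oxooxetan‑2‑yl]‑7‑(triethylsilyloxy)undec‑10‑yn‑2‑yl acetate, via (S)‑5‑(diethylboranyl)pentan‑2‑yl acetate 14 (not isolated), via bis[(S)‑4‑acetoxypentyl]zinc 15 (not isolated)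
Conditions: 13 (5 equiv), Et2BH (from Et3B + BH3·SMe2), 0 °C → rt, evaporate; Et2Zn, 0 °C, evaporate; then 11, Ti(OiPr)4 (2 equiv), (1S,2S)‑1,2‑bis(trifluoromethanesulfonamido)cyclohexane (8 mol %), toluene, −20 °C; aq NH4Cl
Reagents that add atoms: none
Why: Hydroboration and boron–zinc exchange give an ester‑tolerant dialkylzinc, and its Ti/bis‑sulfonamide‑catalysed asymmetric 1,2‑addition delivers the alkyl group to the aldehyde Re face; ligand control is matched with the Felkin–Anh preference of the α‑silyloxy aldehyde, so C9 is set as R (8,9‑anti), and the rigid alkyne keeps the new alkoxide away from the lactone.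

**Step 8**
Reactants: 16 (2S,6R,7S)‑6‑hydroxy‑11‑[(2S,3R)‑3‑methyl‑4‑oxooxetan‑2‑yl]‑7‑(triethylsilyloxy)undec‑10‑yn‑2‑yl acetate
Product: 17 (2S,6R,7S,10Z)‑6‑hydroxy‑11‑[(2R,3R)‑3‑methyl‑4‑oxooxetan‑2‑yl]‑7‑(triethylsilyloxy)undec‑10‑en‑2‑yl acetate
Conditions: H2 (1 atm), Lindlar catalyst, quinoline, EtOAc, 0 °C → rt
Reagents that add atoms: none
Why: Lindlar syn‑semihydrogenation gives the 4Z alkene without hydrogenolysis of the propargylic or allylic C–O bond, and it bends the chain so that the C9–OH can reach the lactone carbonyl.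

**Step 9**
Reactants: 17 (2S,6R,7S,10Z)‑6‑hydroxy‑11‑[(2R,3R)‑3‑methyl‑4‑oxooxetan‑2‑yl]‑7‑(triethylsilyloxy)undec‑10‑en‑2‑yl acetate
Product: 19 (3R,4R,5Z,9S,10R)‑4‑acetoxy‑10‑[(4S)‑4‑acetoxypentyl]‑3‑methyl‑9‑(triethylsilyloxy)‑3,4,7,8,9,10‑hexahydro‑2H‑oxecin‑2‑one, via (3R,4R,5Z,9S,10R)‑10‑[(4S)‑4‑acetoxypentyl]‑4‑hydroxy‑3‑methyl‑9‑(triethylsilyloxy)‑3,4,7,8,9,10‑hexahydro‑2H‑oxecin‑2‑one 18 (not isolated)
Conditions: 17 added by syringe pump (12 h) to (BDI)Zn–N(SiMe3)2 (10 mol %; BDI = N,N′‑bis(2,6‑diisopropylphenyl)‑β‑diketiminate), toluene, final 1 mM, 4 Å MS, 40 °C; concentrate; Ac2O, Et3N, DMAP, 0 °C → rt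
Reagents that add atoms: acetic anhydride, CC(=O)OC(C)=O
Why: Proposed new method: the C9–OH protonolyses the Zn–N bond to give a monomeric (BDI)Zn alkoxide, the lactone C=O binds to the same zinc, O9 adds to C1, and the bicyclic tetrahedral adduct collapses by breaking the strained endocyclic C1–O3 bond (about 23 kcal/mol of β‑lactone strain released against roughly 10–12 kcal/mol taken up by the decanolide); the new Zn–O3 alkoxide passes zinc on to the next C9–OH, so only acyl–O bonds change and C2, C3, C8, C9 and C13 keep their configuration; the closest known reaction types are coordination–insertion ring opening of β‑butyrolactone by single‑site zinc alkoxides (acyl–O cleavage with retention) and translactonisation ring enlargement of ω‑hydroxyalkyl lactones, neither of which has been shown for a β‑lactone growing into a medium ring; the freed C3–OH is then acetylated in the same flask (DMAP‑catalysed acylation).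

**Step 10**
Reactants: 19 (3R,4R,5Z,9S,10R)‑4‑acetoxy‑10‑[(4S)‑4‑acetoxypentyl]‑3‑methyl‑9‑(triethylsilyloxy)‑3,4,7,8,9,10‑hexahydro‑2H‑oxecin‑2‑one
Product: 20 (3R,4R,5Z,9S,10R)‑4‑acetoxy‑10‑[(4S)‑4‑acetoxypentyl]‑9‑hydroxy‑3‑methyl‑3,4,7,8,9,10‑hexahydro‑2H‑oxecin‑2‑one (target)
Conditions: HF·pyridine, pyridine, THF, 0 °C
Reagents that add atoms: none
Why: Buffered fluoride desilylation removes the secondary TES ether under conditions too mild for acetate loss, allylic ionisation or O9→O8 acyl migration, and no stereocentre is involved.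

**Compound list**
1 | (R)‑glycidol | OC[C@@H]1CO1 | starting material
2 | (S)‑triethyl(oxiran‑2‑ylmethoxy)silane | CC[Si](CC)(CC)OC[C@@H]1CO1 | intermediate
3 | 1‑(trimethylsilyl)propyne | CC#C[Si](C)(C)C | starting material
4 | [3‑(trimethylsilyl)prop‑2‑yn‑1‑yl]lithium | [Li]CC#C[Si](C)(C)C | intermediate (not isolated)
5 | lithium (S)‑1‑(triethylsilyloxy)‑6‑(trimethylsilyl)hex‑5‑yn‑2‑olate | CC[Si](CC)(CC)OC[C@@H](O[Li])CCC#C[Si](C)(C)C | intermediate (not isolated)
6 | (S)‑5,6‑bis(triethylsilyloxy)‑1‑(trimethylsilyl)hex‑1‑yne | CC[Si](CC)(CC)OC[C@@H](O[Si](CC)(CC)CC)CCC#C[Si](C)(C)C | intermediate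
7 | [(S)‑5,6‑bis(triethylsilyloxy)hex‑1‑yn‑1‑yl]lithium | CC[Si](CC)(CC)OC[C@@H](O[Si](CC)(CC)CC)CCC#C[Li] | intermediate (not isolated)
8 | (S)‑6,7‑bis(triethylsilyloxy)hept‑2‑ynal | CC[Si](CC)(CC)OC[C@@H](O[Si](CC)(CC)CC)CCC#CC=O | intermediate
9 | propionyl bromide | CCC(=O)Br | starting material
10 | (3R,4S)‑4‑[(5S)‑5,6‑bis(triethylsilyloxy)hex‑1‑yn‑1‑yl]‑3‑methyloxetan‑2‑one | CC[Si](CC)(CC)OC[C@@H](O[Si](CC)(CC)CC)CCC#C[C@H]1OC(=O)[C@@H]1C | intermediate
11 | (S)‑6‑[(2S,3R)‑3‑methyl‑4‑oxooxetan‑2‑yl]‑2‑(triethylsilyloxy)hex‑5‑ynal | O=C[C@@H](O[Si](CC)(CC)CC)CCC#C[C@H]1OC(=O)[C@@H]1C | intermediate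
12 | (S)‑pent‑4‑en‑2‑ol | C[C@H](O)CC=C | starting material
13 | (S)‑pent‑4‑en‑2‑yl acetate | CC(=O)O[C@@H](C)CC=C | intermediate
14 | (S)‑5‑(diethylboranyl)pentan‑2‑yl acetate | CC(=O)O[C@@H](C)CCCB(CC)CC | intermediate (not isolated)
15 | bis[(S)‑4‑acetoxypentyl]zinc | CC(=O)O[C@@H](C)CCC[Zn]CCC[C@H](C)OC(C)=O | intermediate (not isolated)
16 | (2S,6R,7S)‑6‑hydroxy‑11‑[(2S,3R)‑3‑methyl‑4‑oxooxetan‑2‑yl]‑7‑(triethylsilyloxy)undec‑10‑yn‑2‑yl acetate | CC(=O)O[C@@H](C)CCC[C@@H](O)[C@@H](O[Si](CC)(CC)CC)CCC#C[C@H]1OC(=O)[C@@H]1C | intermediate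
17 | (2S,6R,7S,10Z)‑6‑hydroxy‑11‑[(2R,3R)‑3‑methyl‑4‑oxooxetan‑2‑yl]‑7‑(triethylsilyloxy)undec‑10‑en‑2‑yl acetate | CC(=O)O[C@@H](C)CCC[C@@H](O)[C@@H](O[Si](CC)(CC)CC)CC/C=C\[C@H]1OC(=O)[C@@H]1C | intermediate
18 | (3R,4R,5Z,9S,10R)‑10‑[(4S)‑4‑acetoxypentyl]‑4‑hydroxy‑3‑methyl‑9‑(triethylsilyloxy)‑3,4,7,8,9,10‑hexahydro‑2H‑oxecin‑2‑one | CC(=O)O[C@@H](C)CCC[C@H]1OC(=O)[C@H](C)[C@H](O)/C=C\CC[C@@H]1O[Si](CC)(CC)CC | intermediate (not isolated)
19 | (3R,4R,5Z,9S,10R)‑4‑acetoxy‑10‑[(4S)‑4‑acetoxypentyl]‑3‑methyl‑9‑(triethylsilyloxy)‑3,4,7,8,9,10‑hexahydro‑2H‑oxecin‑2‑one | CC(=O)O[C@@H](C)CCC[C@H]1OC(=O)[C@H](C)[C@H](OC(C)=O)/C=C\CC[C@@H]1O[Si](CC)(CC)CC | intermediate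
20 | (3R,4R,5Z,9S,10R)‑4‑acetoxy‑10‑[(4S)‑4‑acetoxypentyl]‑9‑hydroxy‑3‑methyl‑3,4,7,8,9,10‑hexahydro‑2H‑oxecin‑2‑one (CNP0192248.1) | CC(=O)O[C@@H](C)CCC[C@H]1OC(=O)[C@H](C)[C@H](OC(C)=O)/C=C\CC[C@@H]1O | target

**Step count**
Total steps: 10. Longest linear sequence: 9 (steps 1–5 and 7–10).

**Steps most likely to fail**

Step 9 (the new step). There are four risks:
- intermolecular insertion, which gives oligomers;
- TES migration from O8 to O9 at the zinc alkoxide stage, which would lead to the nine‑membered isomer;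
- Lewis‑acid ionisation of the Z‑allylic C3–O bond, which gives a 4→6 rearrangement to a dihydropyranone;
- retro‑aldol cleavage of the Zn–O3 aldolate.

The fallback uses known chemistry and sets out from 17. LiOH (1.1 equiv) in THF/H2O at 0 °C hydrolyses only the strained lactone. This gives (2R,3R,4Z,8S,9R,13S)‑13‑acetoxy‑3,9‑dihydroxy‑2‑methyl‑8‑(triethylsilyloxy)tetradec‑4‑enoic acid F1. Yamaguchi macrolactonisation (2,4,6‑trichlorobenzoyl chloride, Et3N, THF; then DMAP, toluene, 1 mM) closes the ring at the C9–OH. Closure at the C3–OH would only regenerate 17. The fallback rejoins the route at 18, which is acetylated as in step 9.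

Step 4. The trans‑selective cyclocondensation is established for simple aldehydes but not for ynals. The trans/cis ratio or the ee may drop, and bromide or amine may add to the triple bond.

The fallback sets out from 8. Acetyl bromide, iPr2NEt and a chiral Al(III)–triamine (bis‑sulfonamide) catalyst in CH2Cl2 at −50 °C are used. This cyclocondensation is well proven on alkynyl aldehydes, and it gives (S)‑4‑[(5S)‑5,6‑bis(triethylsilyloxy)hex‑1‑yn‑1‑yl]oxetan‑2‑one F2. NaHMDS in THF at −78 °C, followed by MeI, alkylates the lactone enolate on the face opposite the alkynyl group. This gives the trans product and rejoins the route at 10.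

Step 7. Titanium isopropoxide may open the β‑lactone, the hindered α‑silyloxy aldehyde may react slowly or epimerise, and ethyl transfer from residual Et2Zn can compete.

The fallback sets out from borane 14 (made from 13 as in step 7) and aldehyde 11. H2O2 in pH 7 buffer gives (S)‑5‑hydroxypentan‑2‑yl acetate F3. I2, PPh3 and imidazole then give (S)‑5‑iodopentan‑2‑yl acetate F4. F4 and 11 are coupled with CrCl2 and catalytic cobalt phthalocyanine in DMF at rt (alkylchromium addition of the Takai–Utimoto type). This is neutral, titanium‑free and tolerant of esters and lactones. Felkin–Anh control gives the 8,9‑anti alcohol, and the minor 9‑epimer is removed by chromatography. The fallback rejoins the route at 16.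

**Further compounds**
F1 | step 9 | (2R,3R,4Z,8S,9R,13S)‑13‑acetoxy‑3,9‑dihydroxy‑2‑methyl‑8‑(triethylsilyloxy)tetradec‑4‑enoic acid | CC(=O)O[C@@H](C)CCC[C@@H](O)[C@@H](O[Si](CC)(CC)CC)CC/C=C\[C@@H](O)[C@@H](C)C(=O)O
F2 | step 4 | (S)‑4‑[(5S)‑5,6‑bis(triethylsilyloxy)hex‑1‑yn‑1‑yl]oxetan‑2‑one | CC[Si](CC)(CC)OC[C@@H](O[Si](CC)(CC)CC)CCC#C[C@H]1OC(=O)C1
F3 | step 7 | (S)‑5‑hydroxypentan‑2‑yl acetate | CC(=O)O[C@@H](C)CCCO
F4 | step 7 | (S)‑5‑iodopentan‑2‑yl acetate | CC(=O)O[C@@H](C)CCCI
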